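# Total synthesis of CNP0143674.1 by a carbonyl-ylide (5+2) cycloaddition

## Analysis of the target

Target 30 is a spiro compound. A 2,3,4-trimethoxybenzo[7]annulene (arene ring A fused to seven-membered ring B; ring B atoms C4a, C5–C9, C9a) shares C5 with a 3',5'-dimethoxycyclohexa-2',5'-dien-4'-one (ring C, C5 = C1'). Ring B carries three contiguous stereocentres: C7 (R, methyl), C8 (S, methyl) and C9 (R, acetoxy). The two methyl groups are trans, the C8 methyl and the C9 oxygen are trans, and the C7 methyl and the C9 oxygen are therefore cis. C5 is quaternary and crowded by the C4 methoxy group, but it is not a stereocentre, because the two arms of ring C are identical. The sensitive groups are the cross-conjugated dienone (two enol ethers that acid hydrolyses, and a skeleton open to dienone–phenol rearrangement) and the benzylic C9 acetate, which sits para to the C3 methoxy group and can ionise or eliminate towards C8. The difficulty lies in setting the stereotriad on a flexible seven-membered ring and in building an oxidised six-membered ring on the hindered C5. The strategy rests on one feature of ring B: oxygen on C9, trans carbon substituents on C7 and C8, and a C5 that can be a ketone. This is the pattern left when an arene-fused carbonyl ylide spanning C9 and C6 adds to an (E)-crotonate; the surplus C6–O bond is alpha to the ketone and can be removed reductively.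

## Retrosynthetic reasoning

**C9 ester and protecting group (30 ⇐ 29 ⇐ 28).** The acetate is the most labile group and goes on last. Behind it stands alcohol 29 and its silyl ether 28, because the C9 oxygen must be masked while C5 is an electrophile or carries an aldehyde; a free hydroxyl would bridge to C5.

**Oxidation pattern of ring C (28 ⇐ 27 ⇐ 26 ⇐ 25).** The second methoxy group at C5' and the C5'=C6' double bond are removed together. Diosphenol 27 is the enol of a 4',5'-dione, which comes from alpha-hydroxy ketone 26, which comes from enone 25 by enolate oxidation. C5' is the only enolisable position of 25, so no regiochemical question arises.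

**Ring C (25 ⇐ 20 + 23).** The C5–C6' bond and the C2'=C3' bond are cut, a Robinson disconnection. It makes the quaternary C5 from an alpha-aryl aldehyde enolate, the most accessible nucleophile at that carbon, and brings in the first methoxy group with vinyl ketone 23. The forward reaction has to form a quaternary carbon next to a doubly ortho-substituted arene. The spiro centre is stereogenic in 25–27, but the epimers converge in 28.

**One-carbon unit on C5 (20 ⇐ 18).** The C5–CHO bond is cut back to the ketone. A ketone at C5 is what the cycloaddition delivers, so only a homologation is needed.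

**C6–O bond (18 ⇐ 17 ⇐ 16).** The C6 methylene is traced to an ether carbon alpha to the C5 ketone. Single-electron reduction cleaves exactly this bond and no other, and it frees the C9 hydroxyl with its configuration untouched.

**C8 methyl (16 ⇐ 15 ⇐ 14 ⇐ 13 ⇐ 12).** The methyl group is the reduced form of the imide carbonyl. Hydride reduction of the imide also reduces the C5 ketone, so the sequence passes through diol 13, the primary sulfonate 14 and alcohol 15, and the ketone is restored in 16. The oxygen bridge is kept through these steps as internal protection of C9–O and as a rigid frame.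

**Key disconnection (12 ⇐ 7 + 10, through 11).** C9–C8 and C6–C7 are cut. This opens ring B and the oxygen bridge at once and removes all four stereocentres of 12. What remains is ylide 11, generated from diazo ketone 7, and the crotonoyl imide 10. The forward reaction must control regiochemistry, the endo/exo mode and the face of the alkene.

**Starting materials (7 ⇐ 6 ⇐ 4 ⇐ 2 ⇐ 1 + 3; 10 ⇐ 8 + 9; 23 ⇐ 21 + 22).** The diazoacetyl group is traced to a methyl ketone, and that to the aryl bromide. The aldehyde is masked as an acetal while organolithium and amide bases are used. The imide and the vinyl ketone each come from one acylation.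

## Alternatives that were turned down

**Alternative 1:** The acyclic C6–C7–C8 unit is made first, cutting C6–C7 and C7–C8. In the forward key step the silylmethyl boronic ester A1 is homologated twice in one flask with a chiral-diamine-ligated alpha-lithioethyl ester of a hindered benzoic acid. Each 1,2-metallate shift is stereospecific and gives A2.
- In favour: each methyl stereocentre is set by the reagent, so both the relative and the absolute configuration are predictable and any diastereomer can be reached. Silicon and boron are orthogonal handles.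
- Against: no ring closes. Neither arene, nor the C9 oxygen, nor the spiro centre is present in A2. C9 must be set in a separate C–C bond formation, ring B must be closed, and C5 must be made quaternary afterwards. Two stoichiometric chiral-ligand steps at low temperature are needed.
- Comparison: on the reliability of C7/C8 control this alternative is stronger, since the chosen route depends on endo/exo and facial selectivity in one step. In its place the chosen strategy gives ring B, the C9 oxygen tied to C7/C8, and the C5 ketone in that same step.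

**Alternative 2:** Ring C is cut at both C2'=C3' and C5'=C6', a (3+3) closure. In the forward key step the titanium enolate of A4 condenses twice with the 5,5-dicarbaldehyde A3 and gives A5, which is the same compound as 28.
- In favour: both methoxy groups and both double bonds arrive in one operation from a symmetric ketone. No spiro epimers appear. The endgame is shorter than the four steps from 20 to 28.
- Against: A3 is a non-enolisable malonaldehyde on a crowded benzylic carbon. Such formyl groups are lost readily by retro-Claisen-type cleavage under the basic or nucleophilic conditions of an aldol reaction, and the first aldol adduct can revert. Making A3 needs two one-carbon units on the most hindered carbon. The plan is silent on ring B and the stereotriad.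
- Comparison: stronger than the chosen route in endgame step count. The chosen route uses the mono-aldehyde 20, which cannot deformylate in this way, and puts its main step where the target is hardest.

**Alternative 3:** C9a–C9 and C4a–C5 are cut. In the forward key step the aryne released by fluoride from A7 inserts into the ketone–alpha-carbon bond of the beta-keto ester A6 (addition, cyclobutanol-type closure, fragmentation) and gives A8.
- In favour: ring B and the C5 ketone form in one step from a five-membered ring in which trans methyl groups are easy to set. The regiochemistry fits: the enolate carbon adds to the aryne carbon remote from the flanking methoxy group, which places the ketone next to C4–OMe.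
- Against: C9 arrives bearing carbon. The ester must be degraded to an acetoxy group over several steps at a benzylic, doubly activated centre that epimerises easily. A7 and enantiopure A6 each need their own syntheses.
- Comparison: equal or better than the chosen route in reaching a C5-keto benzosuberone quickly. The chosen strategy delivers oxygen on C9 directly, with its configuration coupled to C7 and C8.

Key step: step 6

Assumption: the (4S,5S)-diphenyl-pybox ligand is written for the Yb(OTf)3 catalyst; which ligand enantiomer shields the required face of the bound crotonoyl imide has to be settled by correlation, and the mirror-image ligand is used if the sense is opposite.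

## Route

Step 1
Reactants: 1 2-bromo-3,4,5-trimethoxybenzaldehyde
Product: 2 2-bromo-1-(dimethoxymethyl)-3,4,5-trimethoxybenzene
Conditions: HC(OMe)3, MeOH, TsOH·H2O (cat.), rt; then Et3N
Reagents that add atoms: trimethyl orthoformate, COC(OC)OC; methanol, CO
Why: Acid-catalysed acetalisation driven by the orthoformate; the dimethyl acetal masks the aldehyde against the organolithium and amide bases of steps 2 and 3 and is later removable with very mild acid.

Step 2
Reactants: 2 2-bromo-1-(dimethoxymethyl)-3,4,5-trimethoxybenzene; 3 N-methoxy-N-methylacetamide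
Product: 4 1-[6-(dimethoxymethyl)-2,3,4-trimethoxyphenyl]ethan-1-one
Conditions: n-BuLi, THF, −78 °C; then 3, −78 → 0 °C; aq. NH4Cl
Reagents that add atoms: none
Why: Bromine–lithium exchange followed by acylation of the aryllithium with a Weinreb amide; the chelated tetrahedral adduct prevents over-addition and the acetal is inert to the base.

Step 3
Reactants: 4 1-[6-(dimethoxymethyl)-2,3,4-trimethoxyphenyl]ethan-1-one
Product: 6 2-diazo-1-[6-(dimethoxymethyl)-2,3,4-trimethoxyphenyl]ethan-1-one, via trifluoroacetyl diketone 5 (not isolated)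
Conditions: LiN(SiMe3)2, THF, −78 °C; CF3CO2CH2CF3; aq. NH4Cl; then MsN3, Et3N, H2O, MeCN, rt
Reagents that add atoms: methanesulfonyl azide, CS(=O)(=O)N=[N+]=[N-]
Why: Detrifluoroacetylative diazo transfer: the kinetic methyl-ketone enolate is trifluoroacetylated, and the activated 1,3-diketone 5 accepts the diazo group from the sulfonyl azide with loss of the trifluoroacetyl group, a standard way to terminal aryl diazomethyl ketones without diazomethane.

Step 4
Reactants: 6 2-diazo-1-[6-(dimethoxymethyl)-2,3,4-trimethoxyphenyl]ethan-1-one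
Product: 7 2-(2-diazoacetyl)-3,4,5-trimethoxybenzaldehyde
Conditions: pyridinium p-toluenesulfonate (cat.), acetone/H2O, 0 °C → rt; NaHCO3; used directly
Reagents that add atoms: water, O
Why: Acetal hydrolysis; the acetal carbon is para to a methoxy group, so the oxocarbenium ion forms under acid far too weak to protonate the acceptor-stabilised diazo carbon.

Step 5
Reactants: 8 oxazolidin-2-one; 9 (E)-but-2-enoyl chloride
Product: 10 3-[(E)-but-2-enoyl]oxazolidin-2-one
Conditions: n-BuLi, THF, −78 °C; then 9, −78 → 0 °C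
Reagents that add atoms: none
Why: N-Acylation of the lithiated oxazolidinone; the (E)-geometry of the acid chloride is carried over unchanged.

Step 6
Reactants: 7 2-(2-diazoacetyl)-3,4,5-trimethoxybenzaldehyde; 10 3-[(E)-but-2-enoyl]oxazolidin-2-one
Product: 12 3-{[(6S,7S,8S,9R)-2,3,4-trimethoxy-7-methyl-5-oxo-6,7,8,9-tetrahydro-5H-6,9-epoxybenzo[7]annulen-8-yl]carbonyl}-1,3-oxazolidin-2-one, via 5,6,7-trimethoxy-2-benzopyrylium-4-olate 11 (not isolated)
Conditions: Rh2(OAc)4 (2 mol %), Yb(OTf)3 (10 mol %), 2,6-bis[(4S,5S)-4,5-diphenyl-4,5-dihydrooxazol-2-yl]pyridine (10 mol %), 4 Å MS, CH2Cl2, −10 °C → rt, slow addition of 7 to 10 (2 equiv)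
Reagents that add atoms: none
Why: Rh2(OAc)4 extrudes dinitrogen from 7 and the electrophilic rhodium carbenoid is captured by a lone pair of the neighbouring formyl oxygen, which closes the six-membered oxygen heterocycle (O, C9, C9a, C4a, C5, C6) by C–O bond formation and releases the free ylide 11. Ylide 11 then adds through its termini C9 and C6 to the alkene of 10 in a concerted suprafacial cycloaddition (four π electrons of the C9–O–C6 ylide, two of the alkene), which closes the seven-membered carbocycle in a (5+2) sense and leaves the oxygen as a one-atom bridge; the closest known reaction type is the addition of dirhodium-generated 2-benzopyrylium-4-olates to 3-(2-alkenoyl)oxazolidin-2-ones under lanthanide triflate–pybox catalysis. Regiochemistry follows from the ylide HOMO and the LUMO of the Lewis-acid-bound imide: the enolate-like terminus C6 carries the larger coefficient and bonds to the β-carbon, so the methyl group lands on C7 and the acyl group on C8. C6 and C9 are necessarily cis because the dipole reacts on one face, and C7 and C8 are trans because the (E)-geometry of 10 is retained. C8 relative to C9 is set by the endo mode, in which the chelated acyl group lies under the arene–olate π system and the β-methyl group points to the oxygen side, away from the olate carbon. The absolute configuration is set by the pybox ligand on ytterbium, which binds 10 through both carbonyl groups and shields one face of the s-cis enoyl unit. The step needs chemoselective carbenoid capture (secured by the ortho formyl group and by slow addition of 7, which suppresses carbene dimerisation) and a catalysed pathway that outruns the background addition (secured by the LUMO lowering of the bound imide and by molecular sieves that keep the Lewis acid dry).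

Step 7
Reactants: 12 cycloadduct imide
Product: 13 (6S,7S,8R,9R)-8-(hydroxymethyl)-2,3,4-trimethoxy-7-methyl-6,7,8,9-tetrahydro-5H-6,9-epoxybenzo[7]annulen-5-ol (C5 epimers)
Conditions: LiBH4, MeOH (3 equiv), THF, 0 °C → rt
Reagents that add atoms: none
Why: Reductive cleavage of the N-acyl oxazolidinone to the primary alcohol; the C5 ketone is reduced as well, which is accepted because the carbinol is re-oxidised in step 10, and the mild hydride does not epimerise C8.

Step 8
Reactants: 13 diol
Product: 14 [(6S,7S,8R,9R)-5-hydroxy-2,3,4-trimethoxy-7-methyl-6,7,8,9-tetrahydro-5H-6,9-epoxybenzo[7]annulen-8-yl]methyl 4-methylbenzenesulfonate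
Conditions: TsCl (1.1 equiv), Et3N, DMAP (cat.), CH2Cl2, 0 °C
Reagents that add atoms: 4-methylbenzenesulfonyl chloride, Cc1ccc(cc1)S(Cl)(=O)=O
Why: Sulfonylation is selective for the primary hydroxyl over the hindered secondary benzylic one.

Step 9
Reactants: 14 primary tosylate
Product: 15 (6S,7S,8S,9R)-2,3,4-trimethoxy-7,8-dimethyl-6,7,8,9-tetrahydro-5H-6,9-epoxybenzo[7]annulen-5-ol (C5 epimers)
Conditions: LiEt3BH, THF, 0 °C → rt
Reagents that add atoms: none
Why: SN2 displacement of the primary sulfonate by hydride turns the CH2OTs group into the C8 methyl; the rigid bicycle holds the C5 alkoxide away from the endo CH2OTs carbon, so intramolecular ether formation should not compete.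

Step 10
Reactants: 15 bicyclic alcohol
Product: 16 (6S,7S,8S,9R)-2,3,4-trimethoxy-7,8-dimethyl-6,7,8,9-tetrahydro-5H-6,9-epoxybenzo[7]annulen-5-one
Conditions: Dess–Martin periodinane, NaHCO3, CH2Cl2, rt
Reagents that add atoms: none
Why: Dess–Martin oxidation of the secondary benzylic alcohol restores the ketone that activates the C6–O bond; C6 is a bridgehead and cannot epimerise.

Step 11
Reactants: 16 oxa-bridged ketone
Product: 17 (7R,8S,9R)-9-hydroxy-2,3,4-trimethoxy-7,8-dimethyl-6,7,8,9-tetrahydro-5H-benzo[7]annulen-5-one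
Conditions: SmI2 (2.2 equiv), THF/MeOH, −78 °C
Reagents that add atoms: none
Why: Single-electron reduction of the aryl ketone to the ketyl, β-elimination of the α-alkoxy group and protonation of the samarium enolate cleave only the C6–O bond, a known opening of oxa-bridged ketones from carbonyl-ylide cycloadditions; C7, C8 and C9 are not touched.

Step 12
Reactants: 17 hydroxy ketone
Product: 18 (7R,8S,9R)-9-[(tert-butyldimethylsilyl)oxy]-2,3,4-trimethoxy-7,8-dimethyl-6,7,8,9-tetrahydro-5H-benzo[7]annulen-5-one
Conditions: TBSOTf (1.1 equiv), 2,6-lutidine, CH2Cl2, −78 → 0 °C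
Reagents that add atoms: tert-butyldimethylsilyl trifluoromethanesulfonate, CC(C)(C)[Si](C)(C)OS(=O)(=O)C(F)(F)F
Why: O-Silylation of the secondary alcohol is much faster than enol silylation at low temperature; the silyl ether stops the C9 oxygen from bridging to C5 (hemiketal or cyclic ether formation) in the steps that follow.

Step 13
Reactants: 18 silyloxy ketone
Product: 20 (7R,8S,9R)-9-[(tert-butyldimethylsilyl)oxy]-2,3,4-trimethoxy-7,8-dimethyl-6,7,8,9-tetrahydro-5H-benzo[7]annulene-5-carbaldehyde (C5 epimers), via methoxymethylidene enol ether 19 (not isolated)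
Conditions: Ph3P(CH2OMe)Cl, KN(SiMe3)2, THF, 0 °C → rt; then 0.5 M HCl, THF, 0 °C
Reagents that add atoms: (methoxymethyl)triphenylphosphonium chloride, COC[P+](c1ccccc1)(c1ccccc1)c1ccccc1.[Cl-]; water, O
Why: Wittig methoxymethylenation and hydrolysis of the enol ether (protonation at C5, oxocarbenium ion on the exocyclic carbon) homologate the ketone to the aldehyde; the C5 configuration is immaterial because C5 becomes quaternary in step 15.

Step 14
Reactants: 21 N,2-dimethoxy-N-methylacetamide; 22 vinylmagnesium bromide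
Product: 23 1-methoxybut-3-en-2-one
Conditions: CH2=CHMgBr (22), THF, −20 → 0 °C; inverse quench into cold 1 M HCl; used as a stabilised solution
Reagents that add atoms: none
Why: Grignard addition to a Weinreb amide stops at the ketone stage; the cold acidic quench protonates the released amine before it can add to the new enone.

Step 15
Reactants: 20 aldehyde; 23 1-methoxybut-3-en-2-one
Product: 25 (7R,8S,9R)-9-[(tert-butyldimethylsilyl)oxy]-2,3,3',4-tetramethoxy-7,8-dimethyl-6,7,8,9-tetrahydrospiro[benzo[7]annulene-5,1'-cyclohex[2]en]-4'-one (spiro epimers), via keto aldehyde Michael adduct 24 (not isolated)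
Conditions: 23 (1.5 equiv), DBU (0.2 equiv), THF, 0 °C → rt; then KOH, MeOH, 50 °C
Reagents that add atoms: none
Why: Robinson annulation: the aryl-stabilised aldehyde enolate adds through C5 to the vinyl ketone and makes the quaternary centre, then 24 closes by aldol condensation through the methoxy-bearing methylene (the only enolisation mode that gives a six-membered ring) and dehydrates to the 2-methoxy enone. The spiro centre forms as a mixture, which is of no consequence because both arms of ring C become identical in 28.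

Step 16
Reactants: 25 spiro methoxy enone
Product: 26 (7R,8S,9R)-9-[(tert-butyldimethylsilyl)oxy]-5'-hydroxy-2,3,3',4-tetramethoxy-7,8-dimethyl-6,7,8,9-tetrahydrospiro[benzo[7]annulene-5,1'-cyclohex[2]en]-4'-one (mixture at C5' and the spiro centre)
Conditions: KN(SiMe3)2, THF, −78 °C; then 2-(phenylsulfonyl)-3-phenyloxaziridine, −78 °C; aq. NH4Cl
Reagents that add atoms: 2-(phenylsulfonyl)-3-phenyloxaziridine, O=S(=O)(N1OC1c1ccccc1)c1ccccc1
Why: Enolate hydroxylation with an N-sulfonyloxaziridine; C5' carries the only enolisable hydrogens (C1' is quaternary, so no γ-deprotonation), and the potassium enolate limits addition to the sulfonimine by-product.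

Step 17
Reactants: 26 α-hydroxy ketone
Product: 27 (7R,8S,9R)-9-[(tert-butyldimethylsilyl)oxy]-3'-hydroxy-2,3,4,5'-tetramethoxy-7,8-dimethyl-6,7,8,9-tetrahydrospiro[benzo[7]annulene-5,1'-cyclohexa[2,5]dien]-4'-one (diosphenol; spiro epimers)
Conditions: Dess–Martin periodinane, CH2Cl2, rt
Reagents that add atoms: none
Why: Oxidation of the acyloin to the 1,2-dione, which exists as its enol towards C6' because that tautomer is the cross-conjugated dienone.

Step 18
Reactants: 27 diosphenol
Product: 28 (7R,8S,9R)-9-[(tert-butyldimethylsilyl)oxy]-2,3,3',4,5'-pentamethoxy-7,8-dimethyl-6,7,8,9-tetrahydrospiro[benzo[7]annulene-5,1'-cyclohexa[2,5]dien]-4'-one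
Conditions: Me2SO4, K2CO3, acetone, 50 °C
Reagents that add atoms: dimethyl sulfate, COS(=O)(=O)OC
Why: O-Methylation of the acidic diosphenol hydroxyl by a hard methylating agent; the two arms of ring C are now identical and the spiro carbon is no longer stereogenic, so the epimeric series converge.

Step 19
Reactants: 28 silyl ether
Product: 29 (7R,8S,9R)-9-hydroxy-2,3,3',4,5'-pentamethoxy-7,8-dimethyl-6,7,8,9-tetrahydrospiro[benzo[7]annulene-5,1'-cyclohexa[2,5]dien]-4'-one
Conditions: HF·pyridine, pyridine, THF, 0 °C → rt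
Reagents that add atoms: none
Why: Fluoride-driven desilylation under buffered conditions, which avoid both a free C9 alkoxide (it could add to the dienone) and strong acid (ionisation at C9 or dienone–phenol rearrangement).

Step 20
Reactants: 29 alcohol
Product: 30 (7R,8S,9R)-2,3,3',4,5'-pentamethoxy-7,8-dimethyl-4'-oxo-6,7,8,9-tetrahydrospiro[benzo[7]annulene-5,1'-cyclohexa[2,5]dien]-9-yl acetate
Conditions: Ac2O, pyridine, DMAP (cat.), CH2Cl2, 0 °C → rt
Reagents that add atoms: acetic anhydride, CC(=O)OC(C)=O
Why: DMAP-catalysed O-acylation of the secondary benzylic alcohol; the C9–O bond is not broken, so the configuration is retained.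

## Compound list

1 | 2-bromo-3,4,5-trimethoxybenzaldehyde | COc1cc(C=O)c(Br)c(OC)c1OC | starting material
2 | 2-bromo-1-(dimethoxymethyl)-3,4,5-trimethoxybenzene | COc1cc(C(OC)OC)c(Br)c(OC)c1OC | intermediate
3 | N-methoxy-N-methylacetamide | CC(=O)N(C)OC | starting material
4 | 1-[6-(dimethoxymethyl)-2,3,4-trimethoxyphenyl]ethan-1-one | COc1cc(C(OC)OC)c(C(C)=O)c(OC)c1OC | intermediate
5 | 1-[6-(dimethoxymethyl)-2,3,4-trimethoxyphenyl]-4,4,4-trifluorobutane-1,3-dione | COc1cc(C(OC)OC)c(C(=O)CC(=O)C(F)(F)F)c(OC)c1OC | intermediate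
6 | 2-diazo-1-[6-(dimethoxymethyl)-2,3,4-trimethoxyphenyl]ethan-1-one | COc1cc(C(OC)OC)c(C(=O)C=[N+]=[N-])c(OC)c1OC | intermediate
7 | 2-(2-diazoacetyl)-3,4,5-trimethoxybenzaldehyde | COc1cc(C=O)c(C(=O)C=[N+]=[N-])c(OC)c1OC | intermediate
8 | oxazolidin-2-one | O=C1NCCO1 | starting material
9 | (E)-but-2-enoyl chloride | C/C=C/C(Cl)=O | starting material
10 | 3-[(E)-but-2-enoyl]oxazolidin-2-one | C/C=C/C(=O)N1CCOC1=O | intermediate
11 | 5,6,7-trimethoxy-2-benzopyrylium-4-olate | [O-]C1=C[O+]=Cc2cc(OC)c(OC)c(OC)c12 | intermediate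
12 | 3-{[(6S,7S,8S,9R)-2,3,4-trimethoxy-7-methyl-5-oxo-6,7,8,9-tetrahydro-5H-6,9-epoxybenzo[7]annulen-8-yl]carbonyl}-1,3-oxazolidin-2-one (8-endo acyl; 7-exo methyl) | O=C1[C@@H]2[C@@H](C)[C@H](C(=O)N3CCOC3=O)[C@@H](O2)c2cc(OC)c(OC)c(OC)c12 | intermediate
13 | (6S,7S,8R,9R)-8-(hydroxymethyl)-2,3,4-trimethoxy-7-methyl-6,7,8,9-tetrahydro-5H-6,9-epoxybenzo[7]annulen-5-ol (C5 epimers) | OC1[C@@H]2[C@@H](C)[C@H](CO)[C@@H](O2)c2cc(OC)c(OC)c(OC)c12 | intermediate
14 | [(6S,7S,8R,9R)-5-hydroxy-2,3,4-trimethoxy-7-methyl-6,7,8,9-tetrahydro-5H-6,9-epoxybenzo[7]annulen-8-yl]methyl 4-methylbenzenesulfonate (C5 epimers) | OC1[C@@H]2[C@@H](C)[C@H](COS(=O)(=O)c3ccc(C)cc3)[C@@H](O2)c2cc(OC)c(OC)c(OC)c12 | intermediate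
15 | (6S,7S,8S,9R)-2,3,4-trimethoxy-7,8-dimethyl-6,7,8,9-tetrahydro-5H-6,9-epoxybenzo[7]annulen-5-ol (C5 epimers) | OC1[C@@H]2[C@@H](C)[C@H](C)[C@@H](O2)c2cc(OC)c(OC)c(OC)c12 | intermediate
16 | (6S,7S,8S,9R)-2,3,4-trimethoxy-7,8-dimethyl-6,7,8,9-tetrahydro-5H-6,9-epoxybenzo[7]annulen-5-one | O=C1[C@@H]2[C@@H](C)[C@H](C)[C@@H](O2)c2cc(OC)c(OC)c(OC)c12 | intermediate
17 | (7R,8S,9R)-9-hydroxy-2,3,4-trimethoxy-7,8-dimethyl-6,7,8,9-tetrahydro-5H-benzo[7]annulen-5-one | O=C1C[C@@H](C)[C@H](C)[C@@H](O)c2cc(OC)c(OC)c(OC)c12 | intermediate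
18 | (7R,8S,9R)-9-[(tert-butyldimethylsilyl)oxy]-2,3,4-trimethoxy-7,8-dimethyl-6,7,8,9-tetrahydro-5H-benzo[7]annulen-5-one | O=C1C[C@@H](C)[C@H](C)[C@@H](O[Si](C)(C)C(C)(C)C)c2cc(OC)c(OC)c(OC)c12 | intermediate
19 | tert-butyl{[(7R,8S,9R)-2,3,4-trimethoxy-5-(methoxymethylidene)-7,8-dimethyl-6,7,8,9-tetrahydro-5H-benzo[7]annulen-9-yl]oxy}dimethylsilane (E/Z mixture) | COC=C1C[C@@H](C)[C@H](C)[C@@H](O[Si](C)(C)C(C)(C)C)c2cc(OC)c(OC)c(OC)c12 | intermediate
20 | (7R,8S,9R)-9-[(tert-butyldimethylsilyl)oxy]-2,3,4-trimethoxy-7,8-dimethyl-6,7,8,9-tetrahydro-5H-benzo[7]annulene-5-carbaldehyde (C5 epimers) | O=CC1C[C@@H](C)[C@H](C)[C@@H](O[Si](C)(C)C(C)(C)C)c2cc(OC)c(OC)c(OC)c12 | intermediate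
21 | N,2-dimethoxy-N-methylacetamide | COCC(=O)N(C)OC | starting material
22 | vinylmagnesium bromide | C=C[Mg]Br | starting material
23 | 1-methoxybut-3-en-2-one | COCC(=O)C=C | intermediate
24 | (7R,8S,9R)-9-[(tert-butyldimethylsilyl)oxy]-2,3,4-trimethoxy-5-(4-methoxy-3-oxobutyl)-7,8-dimethyl-6,7,8,9-tetrahydro-5H-benzo[7]annulene-5-carbaldehyde (C5 epimers) | COCC(=O)CCC1(C=O)C[C@@H](C)[C@H](C)[C@@H](O[Si](C)(C)C(C)(C)C)c2cc(OC)c(OC)c(OC)c12 | intermediate
25 | (7R,8S,9R)-9-[(tert-butyldimethylsilyl)oxy]-2,3,3',4-tetramethoxy-7,8-dimethyl-6,7,8,9-tetrahydrospiro[benzo[7]annulene-5,1'-cyclohex[2]en]-4'-one (spiro epimers) | COC1=CC2(CCC1=O)C[C@@H](C)[C@H](C)[C@@H](O[Si](C)(C)C(C)(C)C)c1cc(OC)c(OC)c(OC)c12 | intermediate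
26 | (7R,8S,9R)-9-[(tert-butyldimethylsilyl)oxy]-5'-hydroxy-2,3,3',4-tetramethoxy-7,8-dimethyl-6,7,8,9-tetrahydrospiro[benzo[7]annulene-5,1'-cyclohex[2]en]-4'-one (mixture at C5' and the spiro centre) | COC1=CC2(CC(O)C1=O)C[C@@H](C)[C@H](C)[C@@H](O[Si](C)(C)C(C)(C)C)c1cc(OC)c(OC)c(OC)c12 | intermediate
27 | (7R,8S,9R)-9-[(tert-butyldimethylsilyl)oxy]-3'-hydroxy-2,3,4,5'-tetramethoxy-7,8-dimethyl-6,7,8,9-tetrahydrospiro[benzo[7]annulene-5,1'-cyclohexa[2,5]dien]-4'-one (spiro epimers) | COC1=CC2(C=C(O)C1=O)C[C@@H](C)[C@H](C)[C@@H](O[Si](C)(C)C(C)(C)C)c1cc(OC)c(OC)c(OC)c12 | intermediate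
28 | (7R,8S,9R)-9-[(tert-butyldimethylsilyl)oxy]-2,3,3',4,5'-pentamethoxy-7,8-dimethyl-6,7,8,9-tetrahydrospiro[benzo[7]annulene-5,1'-cyclohexa[2,5]dien]-4'-one | COC1=CC2(C=C(OC)C1=O)C[C@@H](C)[C@H](C)[C@@H](O[Si](C)(C)C(C)(C)C)c1cc(OC)c(OC)c(OC)c12 | intermediate
29 | (7R,8S,9R)-9-hydroxy-2,3,3',4,5'-pentamethoxy-7,8-dimethyl-6,7,8,9-tetrahydrospiro[benzo[7]annulene-5,1'-cyclohexa[2,5]dien]-4'-one | COC1=CC2(C=C(OC)C1=O)C[C@@H](C)[C@H](C)[C@@H](O)c1cc(OC)c(OC)c(OC)c12 | intermediate
30 | (7R,8S,9R)-2,3,3',4,5'-pentamethoxy-7,8-dimethyl-4'-oxo-6,7,8,9-tetrahydrospiro[benzo[7]annulene-5,1'-cyclohexa[2,5]dien]-9-yl acetate | COC1=CC2(C=C(OC)C1=O)C[C@@H](C)[C@H](C)[C@@H](OC(C)=O)c1cc(OC)c(OC)c(OC)c12 | target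

## Step count and least certain steps

Total step count: 20. Longest linear sequence: 18 steps (steps 1–4, 6–13 and 15–20); steps 5 and 14 are side branches.

**Step 6 (key step).** The most likely failure is competition from the exo mode of approach: the bulky ytterbium-bound acyl group may avoid the arene, and the β-methyl group makes the imide a slower dipolarophile, which also gives the uncatalysed addition more room. The ligand fixes the face of the imide and therefore C7 and C8 in either mode, so an exo adduct is wrong only at C9 and at the transient C6. The fallback relays the exo adduct and inverts C9. It sets out from 7 and 10 under the same conditions and returns at 17. The exo cycloadduct F1 should be reduced with LiBH4 to the exo diol F2, tosylated to the exo tosylate F3, reduced with LiEt3BH to the exo dimethyl alcohol F4 and oxidised with Dess–Martin periodinane to the exo bridged ketone F5. SmI2 should then give the 9-epi hydroxy ketone F6. A Mitsunobu esterification (PPh3, diisopropyl azodicarboxylate, 4-nitrobenzoic acid) should invert C9 to the (9R) 4-nitrobenzoate F7, and K2CO3 in MeOH should release 17.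

**Step 15.** The Michael addition has to form a quaternary carbon next to a doubly ortho-substituted arene. If it is slow, the vinyl ketone 23 polymerises, and the adduct can revert or lose its formyl group during the basic closure. The fallback separates annulation from oxygenation. It sets out from 20 and returns at 25. Annulation with the more electrophilic but-3-en-2-one (KOH cat., EtOH) should give the spiro cyclohexenone F8. Nucleophilic epoxidation (H2O2, NaOH, MeOH) should give the 2',3'-epoxy ketone F9. NaOMe in MeOH should open the epoxide at C3', alpha to the carbonyl, and dehydrate to 25.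

**Step 13.** The C5 carbonyl of 18 is twisted and shielded by the C4 methoxy group, so the basic ylide may enolise the ketone towards C6 and fail to add. The fallback uses a non-basic carbenoid and moves the oxygen on afterwards. It sets out from 18 and returns at 20. Methylenation with Cp2TiMe2 (toluene, 70 °C) should give the exocyclic alkene F10. Anti-Markovnikov hydroboration–oxidation (9-BBN; NaOH, H2O2) should give the primary alcohol F11, and Dess–Martin oxidation should give 20.

**Step 4.** The diazo ketone may lose nitrogen under the acid needed for acetal hydrolysis, and in 7 the diazo carbon may slowly attack the liberated aldehyde. The fallback carries the aldehyde at the alcohol oxidation level and reveals it by a neutral oxidation. It sets out from 1 and returns at 7. NaBH4 should give the benzylic alcohol F12, and TBSCl with imidazole the silyl ether F13. Bromine–lithium exchange and acylation with 3 should give the methyl ketone F14. Diazo transfer as in step 3, through the trifluoroacetyl diketone F15 (not isolated), should give the silylated diazo ketone F16. Bu4NF buffered with AcOH should give the hydroxymethyl diazo ketone F17, and MnO2 in CH2Cl2 should give 7.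

**Step 16.** The cross-conjugated enolate may add to the sulfonimine by-product or be over-oxidised, so conversion to 26 may be poor. The fallback introduces the unsaturation first and the oxygen through an epoxide. It sets out from 25, bypasses 26 and 27, and returns at 28. LiN(SiMe3)2 and Me3SiCl should give the trimethylsilyl dienol ether F18. Saegusa–Ito oxidation with Pd(OAc)2 in MeCN (the spent metal is zerovalent palladium) should give the 3'-methoxy dienone F19. Nucleophilic epoxidation (H2O2, NaOH) should be selective for the unsubstituted, more electrophilic enone and give the 5',6'-epoxide F20. NaOMe in MeOH should open it at C5' and dehydrate to 28.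

## Further compounds

F1 | step 6 | 3-{[(6R,7S,8S,9S)-2,3,4-trimethoxy-7-methyl-5-oxo-6,7,8,9-tetrahydro-5H-6,9-epoxybenzo[7]annulen-8-yl]carbonyl}-1,3-oxazolidin-2-one (8-exo acyl; 7-endo methyl) | O=C1[C@H]2[C@@H](C)[C@H](C(=O)N3CCOC3=O)[C@H](O2)c2cc(OC)c(OC)c(OC)c12
F2 | step 6 | (6R,7S,8R,9S)-8-(hydroxymethyl)-2,3,4-trimethoxy-7-methyl-6,7,8,9-tetrahydro-5H-6,9-epoxybenzo[7]annulen-5-ol (C5 epimers) | OC1[C@H]2[C@@H](C)[C@H](CO)[C@H](O2)c2cc(OC)c(OC)c(OC)c12
F3 | step 6 | [(6R,7S,8R,9S)-5-hydroxy-2,3,4-trimethoxy-7-methyl-6,7,8,9-tetrahydro-5H-6,9-epoxybenzo[7]annulen-8-yl]methyl 4-methylbenzenesulfonate (C5 epimers) | OC1[C@H]2[C@@H](C)[C@H](COS(=O)(=O)c3ccc(C)cc3)[C@H](O2)c2cc(OC)c(OC)c(OC)c12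
F4 | step 6 | (6R,7S,8S,9S)-2,3,4-trimethoxy-7,8-dimethyl-6,7,8,9-tetrahydro-5H-6,9-epoxybenzo[7]annulen-5-ol (C5 epimers) | OC1[C@H]2[C@@H](C)[C@H](C)[C@H](O2)c2cc(OC)c(OC)c(OC)c12
F5 | step 6 | (6R,7S,8S,9S)-2,3,4-trimethoxy-7,8-dimethyl-6,7,8,9-tetrahydro-5H-6,9-epoxybenzo[7]annulen-5-one | O=C1[C@H]2[C@@H](C)[C@H](C)[C@H](O2)c2cc(OC)c(OC)c(OC)c12
F6 | step 6 | (7R,8S,9S)-9-hydroxy-2,3,4-trimethoxy-7,8-dimethyl-6,7,8,9-tetrahydro-5H-benzo[7]annulen-5-one | O=C1C[C@@H](C)[C@H](C)[C@H](O)c2cc(OC)c(OC)c(OC)c12
F7 | step 6 | (7R,8S,9R)-2,3,4-trimethoxy-7,8-dimethyl-5-oxo-6,7,8,9-tetrahydro-5H-benzo[7]annulen-9-yl 4-nitrobenzoate | O=C1C[C@@H](C)[C@H](C)[C@@H](OC(=O)c2ccc(cc2)[N+](=O)[O-])c2cc(OC)c(OC)c(OC)c12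
F8 | step 15 | (7R,8S,9R)-9-[(tert-butyldimethylsilyl)oxy]-2,3,4-trimethoxy-7,8-dimethyl-6,7,8,9-tetrahydrospiro[benzo[7]annulene-5,1'-cyclohex[2]en]-4'-one (spiro epimers) | O=C1C=CC2(CC1)C[C@@H](C)[C@H](C)[C@@H](O[Si](C)(C)C(C)(C)C)c1cc(OC)c(OC)c(OC)c12
F9 | step 15 | (7R,8S,9R)-9-[(tert-butyldimethylsilyl)oxy]-2',3'-epoxy-2,3,4-trimethoxy-7,8-dimethyl-6,7,8,9-tetrahydrospiro[benzo[7]annulene-5,1'-cyclohexan]-4'-one (mixture of epimers) | O=C1CCC2(C3OC13)C[C@@H](C)[C@H](C)[C@@H](O[Si](C)(C)C(C)(C)C)c1cc(OC)c(OC)c(OC)c12
F10 | step 13 | tert-butyl{[(7R,8S,9R)-2,3,4-trimethoxy-7,8-dimethyl-5-methylidene-6,7,8,9-tetrahydro-5H-benzo[7]annulen-9-yl]oxy}dimethylsilane | C=C1C[C@@H](C)[C@H](C)[C@@H](O[Si](C)(C)C(C)(C)C)c2cc(OC)c(OC)c(OC)c12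
F11 | step 13 | {(7R,8S,9R)-9-[(tert-butyldimethylsilyl)oxy]-2,3,4-trimethoxy-7,8-dimethyl-6,7,8,9-tetrahydro-5H-benzo[7]annulen-5-yl}methanol (C5 epimers) | OCC1C[C@@H](C)[C@H](C)[C@@H](O[Si](C)(C)C(C)(C)C)c2cc(OC)c(OC)c(OC)c12
F12 | step 4 | (2-bromo-3,4,5-trimethoxyphenyl)methanol | COc1cc(CO)c(Br)c(OC)c1OC
F13 | step 4 | [(2-bromo-3,4,5-trimethoxyphenyl)methoxy](tert-butyl)dimethylsilane | COc1cc(CO[Si](C)(C)C(C)(C)C)c(Br)c(OC)c1OC
F14 | step 4 | 1-[6-({[tert-butyl(dimethyl)silyl]oxy}methyl)-2,3,4-trimethoxyphenyl]ethan-1-one | COc1cc(CO[Si](C)(C)C(C)(C)C)c(C(C)=O)c(OC)c1OC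
F15 | step 4 | 1-[6-({[tert-butyl(dimethyl)silyl]oxy}methyl)-2,3,4-trimethoxyphenyl]-4,4,4-trifluorobutane-1,3-dione | COc1cc(CO[Si](C)(C)C(C)(C)C)c(C(=O)CC(=O)C(F)(F)F)c(OC)c1OC
F16 | step 4 | 1-[6-({[tert-butyl(dimethyl)silyl]oxy}methyl)-2,3,4-trimethoxyphenyl]-2-diazoethan-1-one | COc1cc(CO[Si](C)(C)C(C)(C)C)c(C(=O)C=[N+]=[N-])c(OC)c1OC
F17 | step 4 | 2-diazo-1-[6-(hydroxymethyl)-2,3,4-trimethoxyphenyl]ethan-1-one | COc1cc(CO)c(C(=O)C=[N+]=[N-])c(OC)c1OC
F18 | step 16 | tert-butyl{[(7R,8S,9R)-2,3,3',4-tetramethoxy-7,8-dimethyl-4'-[(trimethylsilyl)oxy]-6,7,8,9-tetrahydrospiro[benzo[7]annulene-5,1'-cyclohexa[2,4]dien]-9-yl]oxy}dimethylsilane (spiro epimers) | COC1=CC2(CC=C1O[Si](C)(C)C)C[C@@H](C)[C@H](C)[C@@H](O[Si](C)(C)C(C)(C)C)c1cc(OC)c(OC)c(OC)c12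
F19 | step 16 | (7R,8S,9R)-9-[(tert-butyldimethylsilyl)oxy]-2,3,3',4-tetramethoxy-7,8-dimethyl-6,7,8,9-tetrahydrospiro[benzo[7]annulene-5,1'-cyclohexa[2,5]dien]-4'-one (spiro epimers) | COC1=CC2(C=CC1=O)C[C@@H](C)[C@H](C)[C@@H](O[Si](C)(C)C(C)(C)C)c1cc(OC)c(OC)c(OC)c12
F20 | step 16 | (7R,8S,9R)-9-[(tert-butyldimethylsilyl)oxy]-5',6'-epoxy-2,3,3',4-tetramethoxy-7,8-dimethyl-6,7,8,9-tetrahydrospiro[benzo[7]annulene-5,1'-cyclohex[2]en]-4'-one (mixture of epimers) | COC1=CC2(C3OC3C1=O)C[C@@H](C)[C@H](C)[C@@H](O[Si](C)(C)C(C)(C)C)c1cc(OC)c(OC)c(OC)c12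
A1 | alternative 1 | dimethyl(phenyl)[(4,4,5,5-tetramethyl-1,3,2-dioxaborolan-2-yl)methyl]silane | C[Si](C)(CB1OC(C)(C)C(C)(C)O1)c1ccccc1
A2 | alternative 1 | dimethyl(phenyl)[(2S,3S)-2-methyl-3-(4,4,5,5-tetramethyl-1,3,2-dioxaborolan-2-yl)butyl]silane | C[Si](C)(C[C@@H](C)[C@H](C)B1OC(C)(C)C(C)(C)O1)c1ccccc1
A3 | alternative 2 | (7R,8S,9R)-9-[(tert-butyldimethylsilyl)oxy]-2,3,4-trimethoxy-7,8-dimethyl-6,7,8,9-tetrahydro-5H-benzo[7]annulene-5,5-dicarbaldehyde | O=CC1(C=O)C[C@@H](C)[C@H](C)[C@@H](O[Si](C)(C)C(C)(C)C)c2cc(OC)c(OC)c(OC)c12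
A4 | alternative 2 | 1,3-dimethoxypropan-2-one | COCC(=O)COC
A5 | alternative 2 | (7R,8S,9R)-9-[(tert-butyldimethylsilyl)oxy]-2,3,3',4,5'-pentamethoxy-7,8-dimethyl-6,7,8,9-tetrahydrospiro[benzo[7]annulene-5,1'-cyclohexa[2,5]dien]-4'-one | COC1=CC2(C=C(OC)C1=O)C[C@@H](C)[C@H](C)[C@@H](O[Si](C)(C)C(C)(C)C)c1cc(OC)c(OC)c(OC)c12
A6 | alternative 3 | methyl (2S,3R)-2,3-dimethyl-5-oxocyclopentane-1-carboxylate | O=C1C[C@@H](C)[C@H](C)C1C(=O)OC
A7 | alternative 3 | 3,4,5-trimethoxy-2-(trimethylsilyl)phenyl trifluoromethanesulfonate | COc1cc(OS(=O)(=O)C(F)(F)F)c([Si](C)(C)C)c(OC)c1OC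
A8 | alternative 3 | methyl (7R,8S,9R)-2,3,4-trimethoxy-7,8-dimethyl-5-oxo-6,7,8,9-tetrahydro-5H-benzo[7]annulene-9-carboxylate | O=C1C[C@@H](C)[C@H](C)[C@@H](C(=O)OC)c2cc(OC)c(OC)c(OC)c12
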